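## Retrosynthetic overview

1. The target comes from oxidation of the C‑2 carbinol of a trans‑hydrindanol acid, which comes from an intramolecular Diels–Alder reaction of an acyclic tetraenyl hydroxy acid. The cyclohexene and the cyclopentane ring close together in the last step; no ring exists before it.
2. The acyclic hydroxy acid comes from a vinylogous Mukaiyama aldol reaction (C4–C5 bond) between a tetraenal and a valinol‑derived vinylketene N,O‑acetal, followed by imide hydrolysis.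
3. The tetraenal comes from glycol cleavage of a diol made from the key step, the Sharpless epoxidation of crotyl alcohol (two C–O bonds). The C3–O bond is displaced with inversion by a tetraenylalane (new one‑flask carboalumination/alkenyl transfer); the C2–O bond is kept and ends as the C‑2 ketone.
4. The tetraenylalane comes from a trienyne built from TMS‑propynal by two formyl‑ylide Wittig reactions and a benzylphosphonate HWE reaction.
5. Stereochemical relay: epoxide C3 → C6 of the chain → (with the auxiliary) C4/C5 → the four ring stereocentres.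

Assumption: 2‑(triphenylphosphoranylidene)butanal and (E)‑2‑ethylhex‑2‑enoic acid are bought as catalogue items.

## Route

Step 1
Reactants: 1 3‑(trimethylsilyl)prop‑2‑ynal; 2 2‑(triphenylphosphoranylidene)butanal
Product: 3 (E)‑2‑ethyl‑5‑(trimethylsilyl)pent‑2‑en‑4‑ynal
Conditions: CH2Cl2, rt
Reagents that add atoms: none
Why: Wittig olefination with a stabilised formyl ylide gives the (E)‑trisubstituted enal under thermodynamic control, and the ynal is far more electrophilic than the product enal, so mono‑homologation is clean.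

Step 2
Reactants: 3 (E)‑2‑ethyl‑5‑(trimethylsilyl)pent‑2‑en‑4‑ynal; 2 2‑(triphenylphosphoranylidene)butanal
Product: 4 (2E,4E)‑2,4‑diethyl‑7‑(trimethylsilyl)hepta‑2,4‑dien‑6‑ynal
Conditions: PhMe, 90 °C
Reagents that add atoms: none
Why: A second Wittig homologation with the same stabilised ylide again places the chain trans to CHO (2E), and the less electrophilic dienal resists a third addition.

Step 3
Reactants: 4 (2E,4E)‑2,4‑diethyl‑7‑(trimethylsilyl)hepta‑2,4‑dien‑6‑ynal; 5 diethyl benzylphosphonate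
Product: 7 [(1E,3E,5E)‑3,5‑diethylocta‑1,3,5‑trien‑7‑yn‑1‑yl]benzene, via TMS‑trienyne 6 (not isolated)
Conditions: t‑BuOK, THF, 0 °C→rt; then K2CO3 (cat.), MeOH, rt
Reagents that add atoms: none
Why: Horner–Wadsworth–Emmons olefination with the benzylphosphonate anion gives the (E)‑styrene, and methanolysis of the alkynyl C–Si bond in the same flask frees the terminal alkyne.

Step 4
Reactants: 8 (E)‑but‑2‑en‑1‑ol
Product: 9 [(2S,3S)‑3‑methyloxiran‑2‑yl]methanol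
Conditions: Ti(OiPr)4 (5 mol%), L‑(+)‑DIPT (6 mol%), t‑BuOOH, 4 Å MS, CH2Cl2, −20 °C
Reagents that add atoms: tert‑butyl hydroperoxide, CC(C)(C)OO
Why: Sharpless asymmetric epoxidation with the L‑(+)‑tartrate–Ti complex forms both C–O bonds on one face of the (E)‑allylic alcohol to give the (2S,3S)‑epoxide; this supplies the oxygen that ends as the C‑2 ketone and the chirality that is passed to carbon in step 5.

Step 5
Reactants: 7 [(1E,3E,5E)‑3,5‑diethylocta‑1,3,5‑trien‑7‑yn‑1‑yl]benzene; 9 [(2S,3S)‑3‑methyloxiran‑2‑yl]methanol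
Product: 11 (2R,3S,4E,6E,8E,10E)‑7,9‑diethyl‑3,5‑dimethyl‑11‑phenylundeca‑4,6,8,10‑tetraene‑1,2‑diol, via tetraenylalane 10 (not isolated)
Conditions: Me3Al (2.0 equiv), Cp2ZrCl2 (25 mol%), CH2Cl2, 0 °C→rt; then 9 (0.9 equiv), hexane–CH2Cl2, −30→0 °C; Rochelle salt
Reagents that add atoms: trimethylaluminium, C[Al](C)C
Why: Proposed new method: Zr‑catalysed syn‑methylalumination (Negishi carboalumination) of the terminal alkyne gives (E)‑alkenyl(dimethyl)alane 10; the leftover Me3Al converts 9 into a dimethylaluminium alkoxide that chelates and activates the epoxide oxygen, and the sp2 ligand of 10 (which transfers faster than methyl) attacks C3 anti to the breaking C–O bond, so C3 is inverted and becomes the C‑methyl stereocentre (3S) while the C2–O bond is kept; the closest known reactions are the C3‑selective opening of 2,3‑epoxy alcohols by trialkyl‑ and alkynylalanes and the opening of simple epoxides by alkenylalanates, neither shown for a carboalumination‑derived polyenylalane on an unprotected epoxy alcohol.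

Step 6
Reactants: 11 (2R,3S,4E,6E,8E,10E)‑7,9‑diethyl‑3,5‑dimethyl‑11‑phenylundeca‑4,6,8,10‑tetraene‑1,2‑diol
Product: 12 (2S,3E,5E,7E,9E)‑6,8‑diethyl‑2,4‑dimethyl‑10‑phenyldeca‑3,5,7,9‑tetraenal
Conditions: NaIO4, THF–pH 7 buffer, 0 °C; used crude at once
Reagents that add atoms: none
Why: Periodate (Malaprade) glycol cleavage under neutral conditions gives the α‑methyl‑β,γ‑unsaturated aldehyde without touching the tetraene, and immediate cold use protects the labile α‑stereocentre.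

Step 7
Reactants: 13 (E)‑2‑ethylhex‑2‑enoic acid; 14 (4S)‑4‑isopropyloxazolidin‑2‑one
Product: 16 (4S)‑3‑[(E)‑2‑ethylhex‑2‑enoyl]‑4‑isopropyloxazolidin‑2‑one, via pivalic mixed anhydride 15 (not isolated)
Conditions: PivCl, Et3N, THF, −20 °C; then 14, LiCl, rt
Reagents that add atoms: none
Why: Mixed‑anhydride N‑acylation (LiCl‑assisted) occurs at the unhindered enoyl carbonyl and forms the C–N bond that carries the auxiliary.

Step 8
Reactants: 16 (4S)‑3‑[(E)‑2‑ethylhex‑2‑enoyl]‑4‑isopropyloxazolidin‑2‑one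
Product: 17 (4S)‑3‑[(1E,3E)‑1‑[(tert‑butyldimethylsilyl)oxy]‑2‑ethylhexa‑1,3‑dien‑1‑yl]‑4‑isopropyloxazolidin‑2‑one
Conditions: TBSCl, NaHMDS, THF, −78 °C
Reagents that add atoms: tert‑butyldimethylsilyl chloride, CC(C)(C)[Si](C)(C)Cl
Why: γ‑Deprotonation of the enoyl imide and O‑silylation of the dienolate give the (1E,3E)‑vinylketene silyl N,O‑acetal (Kobayashi reagent), as in the α‑methyl series.

Step 9
Reactants: 12 (2S,3E,5E,7E,9E)‑6,8‑diethyl‑2,4‑dimethyl‑10‑phenyldeca‑3,5,7,9‑tetraenal; 17 (4S)‑3‑[(1E,3E)‑1‑[(tert‑butyldimethylsilyl)oxy]‑2‑ethylhexa‑1,3‑dien‑1‑yl]‑4‑isopropyloxazolidin‑2‑one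
Product: 18 (4S)‑3‑[(2E,4S,5R,6S,7E,9E,11E,13E)‑2,4,10,12‑tetraethyl‑5‑hydroxy‑6,8‑dimethyl‑14‑phenyltetradeca‑2,7,9,11,13‑pentaenoyl]‑4‑isopropyloxazolidin‑2‑one
Conditions: TiCl4 (1.0 equiv), CH2Cl2, −78 °C; Rochelle salt/NaHCO3 quench; carried on cold
Reagents that add atoms: none
Why: Kobayashi vinylogous Mukaiyama aldol reaction: the TiCl4‑activated aldehyde adds to the γ‑carbon on the diene face opposite the isopropyl group through an open antiperiplanar transition state, giving the 4,5‑anti (4S,5R) adduct with an (E)‑enoyl imide; Felkin addition to the (2S)‑aldehyde gives the same 5,6‑syn isomer, so reagent and substrate control are matched.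

Step 10
Reactants: 18 (4S)‑3‑[(2E,4S,5R,6S,7E,9E,11E,13E)‑2,4,10,12‑tetraethyl‑5‑hydroxy‑6,8‑dimethyl‑14‑phenyltetradeca‑2,7,9,11,13‑pentaenoyl]‑4‑isopropyloxazolidin‑2‑one
Product: 20 (2E,4S,5R,6S,7E,9E,11E,13E)‑2,4,10,12‑tetraethyl‑5‑hydroxy‑6,8‑dimethyl‑14‑phenyltetradeca‑2,7,9,11,13‑pentaenoic acid, via peroxy acid 19 (not isolated)
Conditions: LiOH, H2O2, THF–H2O, 0 °C; Na2SO3; then 1 M HCl to pH 3
Reagents that add atoms: hydrogen peroxide (as LiOOH), OO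
Why: Evans hydroperoxide cleavage: LiOOH attacks the exocyclic imide carbonyl, and sulfite reduces the percarboxylate; at 0 °C the tetraene, the free hydroxyl and the stereocentres are untouched, and the auxiliary is removed before the dienophile carbon becomes quaternary.

Step 11
Reactants: 20 (2E,4S,5R,6S,7E,9E,11E,13E)‑2,4,10,12‑tetraethyl‑5‑hydroxy‑6,8‑dimethyl‑14‑phenyltetradeca‑2,7,9,11,13‑pentaenoic acid
Product: 22 (1S,3S,3aR,4R,5R,7aR)‑3,4,5‑triethyl‑5‑[(1E,3E)‑2‑ethyl‑4‑phenylbuta‑1,3‑dien‑1‑yl]‑1,7‑dimethyl‑2‑oxo‑2,3,3a,4,5,7a‑hexahydro‑1H‑indene‑4‑carboxylic acid (CNP0134269.1), via hydrindanol acid 21 (not isolated)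
Conditions: BHT (cat.), ClCH2CH2Cl (0.01 M), 80 °C; then Dess–Martin periodinane, rt
Reagents that add atoms: none
Why: Intramolecular Diels–Alder reaction of the (7E,9E)‑diene with the (E)‑2‑ethylacrylic acid dienophile: allylic 1,3‑strain at C6 and C4 fixes both π‑faces and forces the trans‑fused transition state, setting C3a, C4, C5 and C7a in one event, and Dess–Martin oxidation then gives the ketone, whose two α‑centres already have the thermodynamically preferred configuration.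

## Compound list

1 | 3‑(trimethylsilyl)prop‑2‑ynal | C[Si](C)(C)C#CC=O | starting material
2 | 2‑(triphenylphosphoranylidene)butanal | CCC(C=O)=P(c1ccccc1)(c1ccccc1)c1ccccc1 | starting material
3 | (E)‑2‑ethyl‑5‑(trimethylsilyl)pent‑2‑en‑4‑ynal | C[Si](C)(C)C#C/C=C(\CC)C=O | intermediate
4 | (2E,4E)‑2,4‑diethyl‑7‑(trimethylsilyl)hepta‑2,4‑dien‑6‑ynal | C[Si](C)(C)C#C/C=C(\CC)/C=C(\CC)C=O | intermediate
5 | diethyl benzylphosphonate | CCOP(=O)(Cc1ccccc1)OCC | starting material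
6 | trimethyl[(3E,5E,7E)‑4,6‑diethyl‑8‑phenylocta‑3,5,7‑trien‑1‑yn‑1‑yl]silane | C[Si](C)(C)C#C/C=C(\CC)/C=C(\CC)/C=C/c1ccccc1 | intermediate (not isolated)
7 | [(1E,3E,5E)‑3,5‑diethylocta‑1,3,5‑trien‑7‑yn‑1‑yl]benzene | C#C/C=C(\CC)/C=C(\CC)/C=C/c1ccccc1 | intermediate
8 | (E)‑but‑2‑en‑1‑ol | C/C=C/CO | starting material
9 | [(2S,3S)‑3‑methyloxiran‑2‑yl]methanol | C[C@@H]1O[C@H]1CO | intermediate
10 | dimethyl[(1E,3E,5E,7E)‑4,6‑diethyl‑2‑methyl‑8‑phenylocta‑1,3,5,7‑tetraen‑1‑yl]alumane | C[Al](C)/C=C(\C)/C=C(\CC)/C=C(\CC)/C=C/c1ccccc1 | intermediate (not isolated)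
11 | (2R,3S,4E,6E,8E,10E)‑7,9‑diethyl‑3,5‑dimethyl‑11‑phenylundeca‑4,6,8,10‑tetraene‑1,2‑diol | OC[C@H](O)[C@@H](C)/C=C(\C)/C=C(\CC)/C=C(\CC)/C=C/c1ccccc1 | intermediate
12 | (2S,3E,5E,7E,9E)‑6,8‑diethyl‑2,4‑dimethyl‑10‑phenyldeca‑3,5,7,9‑tetraenal | O=C[C@@H](C)/C=C(\C)/C=C(\CC)/C=C(\CC)/C=C/c1ccccc1 | intermediate
13 | (E)‑2‑ethylhex‑2‑enoic acid | CCC/C=C(\CC)C(=O)O | starting material
14 | (4S)‑4‑isopropyloxazolidin‑2‑one | CC(C)[C@H]1COC(=O)N1 | starting material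
15 | (E)‑2‑ethylhex‑2‑enoic pivalic anhydride | CCC/C=C(\CC)C(=O)OC(=O)C(C)(C)C | intermediate (not isolated)
16 | (4S)‑3‑[(E)‑2‑ethylhex‑2‑enoyl]‑4‑isopropyloxazolidin‑2‑one | CCC/C=C(\CC)C(=O)N1[C@@H](C(C)C)COC1=O | intermediate
17 | (4S)‑3‑[(1E,3E)‑1‑[(tert‑butyldimethylsilyl)oxy]‑2‑ethylhexa‑1,3‑dien‑1‑yl]‑4‑isopropyloxazolidin‑2‑one | CC/C=C/C(CC)=C(/O[Si](C)(C)C(C)(C)C)N1[C@@H](C(C)C)COC1=O | intermediate
18 | (4S)‑3‑[(2E,4S,5R,6S,7E,9E,11E,13E)‑2,4,10,12‑tetraethyl‑5‑hydroxy‑6,8‑dimethyl‑14‑phenyltetradeca‑2,7,9,11,13‑pentaenoyl]‑4‑isopropyloxazolidin‑2‑one | O=C(N1[C@@H](C(C)C)COC1=O)/C(CC)=C/[C@H](CC)[C@H](O)[C@@H](C)/C=C(\C)/C=C(\CC)/C=C(\CC)/C=C/c1ccccc1 | intermediate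
19 | (2E,4S,5R,6S,7E,9E,11E,13E)‑2,4,10,12‑tetraethyl‑5‑hydroxy‑6,8‑dimethyl‑14‑phenyltetradeca‑2,7,9,11,13‑pentaeneperoxoic acid | OOC(=O)/C(CC)=C/[C@H](CC)[C@H](O)[C@@H](C)/C=C(\C)/C=C(\CC)/C=C(\CC)/C=C/c1ccccc1 | intermediate (not isolated)
20 | (2E,4S,5R,6S,7E,9E,11E,13E)‑2,4,10,12‑tetraethyl‑5‑hydroxy‑6,8‑dimethyl‑14‑phenyltetradeca‑2,7,9,11,13‑pentaenoic acid | OC(=O)/C(CC)=C/[C@H](CC)[C@H](O)[C@@H](C)/C=C(\C)/C=C(\CC)/C=C(\CC)/C=C/c1ccccc1 | intermediate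
21 | (1S,2R,3S,3aR,4R,5R,7aR)‑3,4,5‑triethyl‑5‑[(1E,3E)‑2‑ethyl‑4‑phenylbuta‑1,3‑dien‑1‑yl]‑2‑hydroxy‑1,7‑dimethyl‑2,3,3a,4,5,7a‑hexahydro‑1H‑indene‑4‑carboxylic acid | CCC(/C=C/c1ccccc1)=C\[C@@]1(CC)C=C(C)[C@@H]2[C@H]([C@H](CC)[C@H](O)[C@H]2C)[C@@]1(CC)C(=O)O | intermediate (not isolated)
22 | (1S,3S,3aR,4R,5R,7aR)‑3,4,5‑triethyl‑5‑[(1E,3E)‑2‑ethyl‑4‑phenylbuta‑1,3‑dien‑1‑yl]‑1,7‑dimethyl‑2‑oxo‑2,3,3a,4,5,7a‑hexahydro‑1H‑indene‑4‑carboxylic acid | CCC(/C=C/c1ccccc1)=C\[C@@]1(CC)C=C(C)[C@@H]2[C@H]([C@H](CC)C(=O)[C@H]2C)[C@@]1(CC)C(=O)O | target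

## Step count and risks

Total: 11 steps (each one‑flask sequence counted as one step). Longest linear sequence: 8 steps (1, 2, 3, 5, 6, 9, 10, 11).

**Step 5 (the new alkenyl transfer).** Methyl transfer or attack at C2 may compete. The fallback sets out from 7 and comes back at 12, using known reaction types only. The carboalumination of 7 is quenched with iodine to give [(1E,3E,5E,7E)‑3,5‑diethyl‑8‑iodo‑7‑methylocta‑1,3,5,7‑tetraen‑1‑yl]benzene F1. Stille coupling with (E)‑3‑(tributylstannyl)prop‑2‑en‑1‑ol gives (2E,4E,6E,8E,10E)‑7,9‑diethyl‑5‑methyl‑11‑phenylundeca‑2,4,6,8,10‑pentaen‑1‑ol F2. Sharpless epoxidation with D‑(−)‑DIPT gives [(2R,3R)‑3‑[(1E,3E,5E,7E)‑4,6‑diethyl‑2‑methyl‑8‑phenylocta‑1,3,5,7‑tetraen‑1‑yl]oxiran‑2‑yl]methanol F3. Trimethylaluminium opens the allylic C3–O bond with inversion to give (2S,3S,4E,6E,8E,10E)‑7,9‑diethyl‑3,5‑dimethyl‑11‑phenylundeca‑4,6,8,10‑tetraene‑1,2‑diol F4, the C2 epimer of 11. Periodate cleavage then gives 12. Here methyl, not the polyene, is the nucleophile.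

**Step 9 (vinylogous aldol).** The tetraenal is Lewis‑acid‑sensitive and epimerisable, and 18 could cyclise before the auxiliary is removed. The fallback sets out from 12 and comes back at 20. A D‑proline‑catalysed cross‑aldol reaction of 12 with butanal (slow addition, DMF, 4 °C) gives the anti aldol (2R,3R,4S,5E,7E,9E,11E)‑2,8,10‑triethyl‑3‑hydroxy‑4,6‑dimethyl‑12‑phenyldodeca‑5,7,9,11‑tetraenal F5. Wittig reaction with ethyl 2‑(triphenylphosphoranylidene)butanoate gives ethyl (2E,4S,5R,6S,7E,9E,11E,13E)‑2,4,10,12‑tetraethyl‑5‑hydroxy‑6,8‑dimethyl‑14‑phenyltetradeca‑2,7,9,11,13‑pentaenoate F6. LiOH hydrolysis of this unhindered enoate gives 20. Butanal self‑aldol will compete with this hindered acceptor, so the fallback is expected to be lower‑yielding.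

**Step 10 (imide hydrolysis).** Hydroperoxide may attack the polyene, or hydroxide may open the oxazolidinone ring. The fallback sets out from 18 and comes back at 20. LiBH4 removes the auxiliary reductively to give (2E,4S,5R,6S,7E,9E,11E,13E)‑2,4,10,12‑tetraethyl‑6,8‑dimethyl‑14‑phenyltetradeca‑2,7,9,11,13‑pentaene‑1,5‑diol F7. Selective oxidation of the primary allylic alcohol (TEMPO, PhI(OAc)2) gives (2E,4S,5R,6S,7E,9E,11E,13E)‑2,4,10,12‑tetraethyl‑5‑hydroxy‑6,8‑dimethyl‑14‑phenyltetradeca‑2,7,9,11,13‑pentaenal F8. Pinnick oxidation (NaClO2, NaH2PO4, 2‑methyl‑2‑butene) gives 20, or 21 directly if the enal has already cyclised.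

Further compounds
F1 | step 5 | [(1E,3E,5E,7E)‑3,5‑diethyl‑8‑iodo‑7‑methylocta‑1,3,5,7‑tetraen‑1‑yl]benzene | I/C=C(\C)/C=C(\CC)/C=C(\CC)/C=C/c1ccccc1
F2 | step 5 | (2E,4E,6E,8E,10E)‑7,9‑diethyl‑5‑methyl‑11‑phenylundeca‑2,4,6,8,10‑pentaen‑1‑ol | OC/C=C/C=C(\C)/C=C(\CC)/C=C(\CC)/C=C/c1ccccc1
F3 | step 5 | [(2R,3R)‑3‑[(1E,3E,5E,7E)‑4,6‑diethyl‑2‑methyl‑8‑phenylocta‑1,3,5,7‑tetraen‑1‑yl]oxiran‑2‑yl]methanol | OC[C@H]1O[C@@H]1/C=C(\C)/C=C(\CC)/C=C(\CC)/C=C/c1ccccc1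
F4 | step 5 | (2S,3S,4E,6E,8E,10E)‑7,9‑diethyl‑3,5‑dimethyl‑11‑phenylundeca‑4,6,8,10‑tetraene‑1,2‑diol | OC[C@@H](O)[C@@H](C)/C=C(\C)/C=C(\CC)/C=C(\CC)/C=C/c1ccccc1
F5 | step 9 | (2R,3R,4S,5E,7E,9E,11E)‑2,8,10‑triethyl‑3‑hydroxy‑4,6‑dimethyl‑12‑phenyldodeca‑5,7,9,11‑tetraenal | O=C[C@H](CC)[C@H](O)[C@@H](C)/C=C(\C)/C=C(\CC)/C=C(\CC)/C=C/c1ccccc1
F6 | step 9 | ethyl (2E,4S,5R,6S,7E,9E,11E,13E)‑2,4,10,12‑tetraethyl‑5‑hydroxy‑6,8‑dimethyl‑14‑phenyltetradeca‑2,7,9,11,13‑pentaenoate | CCOC(=O)/C(CC)=C/[C@H](CC)[C@H](O)[C@@H](C)/C=C(\C)/C=C(\CC)/C=C(\CC)/C=C/c1ccccc1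
F7 | step 10 | (2E,4S,5R,6S,7E,9E,11E,13E)‑2,4,10,12‑tetraethyl‑6,8‑dimethyl‑14‑phenyltetradeca‑2,7,9,11,13‑pentaene‑1,5‑diol | OC/C(CC)=C/[C@H](CC)[C@H](O)[C@@H](C)/C=C(\C)/C=C(\CC)/C=C(\CC)/C=C/c1ccccc1
F8 | step 10 | (2E,4S,5R,6S,7E,9E,11E,13E)‑2,4,10,12‑tetraethyl‑5‑hydroxy‑6,8‑dimethyl‑14‑phenyltetradeca‑2,7,9,11,13‑pentaenal | O=C/C(CC)=C/[C@H](CC)[C@H](O)[C@@H](C)/C=C(\C)/C=C(\CC)/C=C(\CC)/C=C/c1ccccc1
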